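Ring C of the flavonol is cut at O1–C2 and C3–C4. The disconnection exploits three facts: ring A carries O1 and C4 on adjacent carbons (C8a, C4a), C2 bears ring B, and C3 bears a heteroatom. A salicylaldehyde (ring A plus C4) and a β-nitrostyrene (C2, C3, ring B; nitro standing in for the C3 oxygen) therefore map onto the target directly. One amine-mediated oxa-Michael–Henry condensation forms both bonds and closes ring C as a 2-aryl-3-nitro-2H-chromene. The precursors are a benzyl-protected 2-hydroxy-3-methoxybenzaldehyde and the benzyl-protected (E)-nitrostyrene. Alkaline peroxide then turns the nitroalkene into the 3-hydroxy-4-pyranone, and hydrogenolysis frees the phenols.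

Key step: step 11

Remark: the target is 3,5,7-trihydroxy-2-(3,5-dihydroxy-4-methoxyphenyl)-8-methoxy-4H-chromen-4-one and has no stereocentre. Its ring A pattern (5-OH, 7-OH, 8-OMe) requires the methoxy group at C3 of the salicylaldehyde (ortho to the phenol) and benzyloxy groups at its C4 and C6. Compounds 1, 10 and 14 are taken as commercial.

**Ring A: salicylaldehyde 9**

Step 1
Reactants: 1 2,4,6-trihydroxybenzaldehyde
Product: 2 2,4-bis(benzyloxy)-6-hydroxybenzaldehyde
Conditions: BnBr (2.05 equiv), K2CO3 (2.2 equiv), DMF, 0 °C → rt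
Reagents that add atoms: benzyl bromide, BrCc1ccccc1
Why: Williamson etherification in which the 4-OH (most acidic, para to the formyl group) and one ortho OH are alkylated, while the last ortho OH stays hydrogen-bonded to the carbonyl and is the least nucleophilic, so the bis-ether with one chelated phenol should dominate with two equivalents of halide.

Step 2
Reactants: 2 2,4-bis(benzyloxy)-6-hydroxybenzaldehyde
Product: 3 2,4-bis(benzyloxy)-6-(methoxymethoxy)benzaldehyde
Conditions: NaH (1.1 equiv), MOMCl (1.2 equiv), DMF, 0 °C → rt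
Reagents that add atoms: chloromethyl methyl ether, COCCl
Why: Williamson-type O-alkylation of the sodium phenoxide by the reactive α-chloro ether masks the future O1 phenol as an acetal that survives peracid, base and methylation and is later removed by mild acid without touching benzyl ethers.

Step 3
Reactants: 3 2,4-bis(benzyloxy)-6-(methoxymethoxy)benzaldehyde
Product: 5 2,4-bis(benzyloxy)-6-(methoxymethoxy)phenol, via aryl formate 4 (not isolated)
Conditions: mCPBA (1.2 equiv), CH2Cl2, 0 °C → rt; aqueous wash; then K2CO3 (cat.), MeOH, rt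
Reagents that add atoms: 3-chloroperoxybenzoic acid, OOC(=O)c1cccc(Cl)c1
Why: Dakin oxidation in its Baeyer–Villiger form, in which the peracid adduct of the aldehyde rearranges by migration of the very electron-rich aryl group (three ortho/para oxygen donors) to formate 4, which is then methanolysed to the phenol.

Step 4
Reactants: 5 2,4-bis(benzyloxy)-6-(methoxymethoxy)phenol
Product: 6 1,5-bis(benzyloxy)-2-methoxy-3-(methoxymethoxy)benzene
Conditions: MeI (1.5 equiv), K2CO3 (1.5 equiv), DMF, rt
Reagents that add atoms: iodomethane, CI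
Why: Williamson methylation of the only free phenol fixes the methoxy group that becomes the C8 substituent of the target.

Step 5
Reactants: 6 1,5-bis(benzyloxy)-2-methoxy-3-(methoxymethoxy)benzene
Product: 7 3,5-bis(benzyloxy)-2-methoxyphenol
Conditions: HCl (cat.), MeOH/THF, 50 °C
Reagents that add atoms: none
Why: Acid-catalysed acetal exchange to methanol cleaves the MOM ether selectively, since aryl benzyl and aryl methyl ethers are inert to dilute methanolic HCl.

Step 6
Reactants: 7 3,5-bis(benzyloxy)-2-methoxyphenol
Product: 9 4,6-bis(benzyloxy)-2-hydroxy-3-methoxybenzaldehyde, via salicyl alcohol 8 (not isolated)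
Conditions: (CH2O)n (6 equiv), MgCl2 (2 equiv), Et3N (4 equiv), MeCN, reflux; then 1 M HCl
Reagents that add atoms: paraformaldehyde (reacts as formaldehyde), C=O
Why: Magnesium-mediated ortho-formylation (Casnati–Skattebøl), in which the magnesium phenoxide of 7 delivers formaldehyde through a chelate to C6, the only unsubstituted ortho position, and salicyl alcohol 8 is oxidised in the flask by a second formaldehyde through Oppenauer-type hydride transfer, so the para position between the two benzyloxy groups is not attacked.

**Ring B: nitrostyrene 16**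

Step 7
Reactants: 10 methyl 3,5-dihydroxy-4-methoxybenzoate
Product: 11 methyl 3,5-bis(benzyloxy)-4-methoxybenzoate
Conditions: BnBr (2.3 equiv), K2CO3 (3 equiv), DMF, 60 °C
Reagents that add atoms: benzyl bromide, BrCc1ccccc1
Why: Williamson etherification of both phenols, with the ester and the methyl ether inert under carbonate conditions.

Step 8
Reactants: 11 methyl 3,5-bis(benzyloxy)-4-methoxybenzoate
Product: 12 [3,5-bis(benzyloxy)-4-methoxyphenyl]methanol
Conditions: LiAlH4 (1.0 equiv), THF, 0 °C → rt; then H2O
Reagents that add atoms: none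
Why: Hydride reduction of the aryl ester to the primary benzylic alcohol, aryl ethers being inert to LiAlH4.

Step 9
Reactants: 12 [3,5-bis(benzyloxy)-4-methoxyphenyl]methanol
Product: 13 3,5-bis(benzyloxy)-4-methoxybenzaldehyde
Conditions: activated MnO2 (10 equiv), CH2Cl2, rt
Reagents that add atoms: none
Why: Activated MnO2 oxidises benzylic alcohols selectively to aldehydes and does not carry the oxidation on to the acid.

Step 10
Reactants: 13 3,5-bis(benzyloxy)-4-methoxybenzaldehyde; 14 nitromethane
Product: 16 (E)-1,3-bis(benzyloxy)-2-methoxy-5-(2-nitrovinyl)benzene, via nitro alcohol 15 (not isolated)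
Conditions: MeNO2 (10 equiv), NH4OAc (0.3 equiv), AcOH, 100 °C
Reagents that add atoms: none
Why: Henry (nitroaldol) condensation followed by dehydration of nitro alcohol 15 under the hot acidic ammonium acetate conditions, the conjugated (E)-alkene being the thermodynamic isomer, which sets the double-bond geometry.

**Key step and endgame**

Step 11
Reactants: 9 4,6-bis(benzyloxy)-2-hydroxy-3-methoxybenzaldehyde; 16 (E)-1,3-bis(benzyloxy)-2-methoxy-5-(2-nitrovinyl)benzene
Product: 19 racemic 5,7-bis(benzyloxy)-2-[3,5-bis(benzyloxy)-4-methoxyphenyl]-8-methoxy-3-nitro-2H-chromene, via oxa-Michael adduct 17 (not isolated), via nitrochromanol 18 (not isolated)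
Conditions: 16 (1.3 equiv), DABCO (0.5 equiv), MeCN (ca. 2 M), 4 Å MS, 60 °C
Reagents that add atoms: none
Why: DABCO deprotonates the single free phenol of 9 and the phenoxide adds to the aryl-bearing β-carbon of 16 (oxa-Michael, O1–C2) to give the nitronate of 17, which attacks the ortho formyl carbon in an intramolecular Henry reaction (C3–C4, 6-exo-trig closure of ring C) to give 18; E1cB loss of water, driven by conjugation of the nitroalkene with ring A and by the sieves, makes the sequence irreversible. The closest known reaction type is the tertiary-amine-catalysed oxa-Michael–Henry condensation of substituted salicylaldehydes with β-nitrostyrenes to 2-aryl-3-nitro-2H-chromenes. The one new stereocentre, C2, is formed without control as a racemate, which is acceptable because it becomes sp2 in step 12. The selectivity needed is regiochemical and is fixed by the polarity of the nitroalkene: oxygen can bond only to the β-carbon that carries ring B, and the nitro-bearing carbon can bond only to the formyl carbon, so ring B ends at C2 and nitrogen at C3. Chemoselectivity is secured by protection, since every other phenol is a benzyl or methyl ether and 9 offers one nucleophilic oxygen and one electrophilic carbonyl. Because both partners are electron-rich and the formyl group is flanked by a benzyloxy group, high concentration, moderate heating and an excess of 16 are planned to offset a slow closure.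

Step 12
Reactants: 19 racemic 5,7-bis(benzyloxy)-2-[3,5-bis(benzyloxy)-4-methoxyphenyl]-8-methoxy-3-nitro-2H-chromene
Product: 22 5,7-bis(benzyloxy)-2-[3,5-bis(benzyloxy)-4-methoxyphenyl]-3-hydroxy-8-methoxy-4H-chromen-4-one, via nitro epoxide 20 (not isolated), via ketol 21 (not isolated)
Conditions: 30% aq. H2O2 (4 equiv), 2 M aq. NaOH (3 equiv), THF/MeOH, 0 °C → rt; then AcOH
Reagents that add atoms: hydrogen peroxide, OO; sodium hydroxide, [Na+].[OH-]
Why: Nucleophilic (Weitz–Scheffer-type) epoxidation of the electron-poor nitroalkene gives nitro epoxide 20, hydroxide opens it at the benzylic C4 with expulsion of nitrite from C3 to give α-ketol 21, and excess peroxide oxidises the derived enediolate to the 3,4-dione, whose enolisation through C2–H (removing the C2 stereocentre) gives the aromatic 3-hydroxy-4-pyranone, a product type that tolerates alkaline peroxide as Algar–Flynn–Oyamada conditions show.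

Step 13
Reactants: 22 5,7-bis(benzyloxy)-2-[3,5-bis(benzyloxy)-4-methoxyphenyl]-3-hydroxy-8-methoxy-4H-chromen-4-one
Product: 23 3,5,7-trihydroxy-2-(3,5-dihydroxy-4-methoxyphenyl)-8-methoxy-4H-chromen-4-one
Conditions: H2 (1 atm), 10% Pd/C, THF/MeOH (1:1), rt
Reagents that add atoms: none
Why: Catalytic hydrogenolysis cleaves the four benzylic C–O bonds, while the aryl methyl ethers and the aromatic 3-hydroxychromone core are not reduced under one atmosphere of hydrogen at room temperature.

**Compound list**

1 | 2,4,6-trihydroxybenzaldehyde | O=Cc1c(O)cc(O)cc1O | starting material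
2 | 2,4-bis(benzyloxy)-6-hydroxybenzaldehyde | O=Cc1c(O)cc(OCc2ccccc2)cc1OCc1ccccc1 | intermediate
3 | 2,4-bis(benzyloxy)-6-(methoxymethoxy)benzaldehyde | O=Cc1c(OCOC)cc(OCc2ccccc2)cc1OCc1ccccc1 | intermediate
4 | 2,4-bis(benzyloxy)-6-(methoxymethoxy)phenyl formate | O=COc1c(OCOC)cc(OCc2ccccc2)cc1OCc1ccccc1 | intermediate (not isolated)
5 | 2,4-bis(benzyloxy)-6-(methoxymethoxy)phenol | Oc1c(OCOC)cc(OCc2ccccc2)cc1OCc1ccccc1 | intermediate
6 | 1,5-bis(benzyloxy)-2-methoxy-3-(methoxymethoxy)benzene | COc1c(OCOC)cc(OCc2ccccc2)cc1OCc1ccccc1 | intermediate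
7 | 3,5-bis(benzyloxy)-2-methoxyphenol | COc1c(O)cc(OCc2ccccc2)cc1OCc1ccccc1 | intermediate
8 | 3,5-bis(benzyloxy)-2-(hydroxymethyl)-6-methoxyphenol (present as its magnesium phenoxide) | OCc1c(O)c(OC)c(OCc2ccccc2)cc1OCc1ccccc1 | intermediate (not isolated)
9 | 4,6-bis(benzyloxy)-2-hydroxy-3-methoxybenzaldehyde | O=Cc1c(O)c(OC)c(OCc2ccccc2)cc1OCc1ccccc1 | intermediate
10 | methyl 3,5-dihydroxy-4-methoxybenzoate | COC(=O)c1cc(O)c(OC)c(O)c1 | starting material
11 | methyl 3,5-bis(benzyloxy)-4-methoxybenzoate | COC(=O)c1cc(OCc2ccccc2)c(OC)c(OCc2ccccc2)c1 | intermediate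
12 | [3,5-bis(benzyloxy)-4-methoxyphenyl]methanol | OCc1cc(OCc2ccccc2)c(OC)c(OCc2ccccc2)c1 | intermediate
13 | 3,5-bis(benzyloxy)-4-methoxybenzaldehyde | O=Cc1cc(OCc2ccccc2)c(OC)c(OCc2ccccc2)c1 | intermediate
14 | nitromethane | C[N+](=O)[O-] | starting material
15 | racemic 1-[3,5-bis(benzyloxy)-4-methoxyphenyl]-2-nitroethanol | OC(C[N+](=O)[O-])c1cc(OCc2ccccc2)c(OC)c(OCc2ccccc2)c1 | intermediate (not isolated)
16 | (E)-1,3-bis(benzyloxy)-2-methoxy-5-(2-nitrovinyl)benzene | O=[N+]([O-])/C=C/c1cc(OCc2ccccc2)c(OC)c(OCc2ccccc2)c1 | intermediate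
17 | racemic 4,6-bis(benzyloxy)-2-{1-[3,5-bis(benzyloxy)-4-methoxyphenyl]-2-nitroethoxy}-3-methoxybenzaldehyde (present as its nitronate) | O=Cc1c(OC(C[N+](=O)[O-])c2cc(OCc3ccccc3)c(OC)c(OCc3ccccc3)c2)c(OC)c(OCc2ccccc2)cc1OCc1ccccc1 | intermediate (not isolated)
18 | 5,7-bis(benzyloxy)-2-[3,5-bis(benzyloxy)-4-methoxyphenyl]-8-methoxy-3-nitrochroman-4-ol (racemic, mixture of diastereomers) | OC1c2c(OCc3ccccc3)cc(OCc3ccccc3)c(OC)c2OC(c2cc(OCc3ccccc3)c(OC)c(OCc3ccccc3)c2)C1[N+](=O)[O-] | intermediate (not isolated)
19 | racemic 5,7-bis(benzyloxy)-2-[3,5-bis(benzyloxy)-4-methoxyphenyl]-8-methoxy-3-nitro-2H-chromene | [O-][N+](=O)C1=Cc2c(OCc3ccccc3)cc(OCc3ccccc3)c(OC)c2OC1c1cc(OCc2ccccc2)c(OC)c(OCc2ccccc2)c1 | intermediate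
20 | 5,7-bis(benzyloxy)-2-[3,5-bis(benzyloxy)-4-methoxyphenyl]-3,4-epoxy-8-methoxy-3-nitrochroman (racemic, relative configuration not controlled) | [O-][N+](=O)C12OC1c1c(OCc3ccccc3)cc(OCc3ccccc3)c(OC)c1OC2c1cc(OCc2ccccc2)c(OC)c(OCc2ccccc2)c1 | intermediate (not isolated)
21 | 5,7-bis(benzyloxy)-2-[3,5-bis(benzyloxy)-4-methoxyphenyl]-4-hydroxy-8-methoxychroman-3-one (racemic, mixture of diastereomers) | OC1c2c(OCc3ccccc3)cc(OCc3ccccc3)c(OC)c2OC(c2cc(OCc3ccccc3)c(OC)c(OCc3ccccc3)c2)C1=O | intermediate (not isolated)
22 | 5,7-bis(benzyloxy)-2-[3,5-bis(benzyloxy)-4-methoxyphenyl]-3-hydroxy-8-methoxy-4H-chromen-4-one | COc1c(OCc2ccccc2)cc(-c2oc3c(OC)c(OCc4ccccc4)cc(OCc4ccccc4)c3c(=O)c2O)cc1OCc1ccccc1 | intermediate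
23 | 3,5,7-trihydroxy-2-(3,5-dihydroxy-4-methoxyphenyl)-8-methoxy-4H-chromen-4-one | COc1c(O)cc(-c2oc3c(OC)c(O)cc(O)c3c(=O)c2O)cc1O | target

Total step count: 13
Longest linear sequence: 9 steps (steps 1–6, then 11, 12 and 13)

**Steps most likely to fail**

1. Step 11 (key step). The oxa-Michael addition is reversible, and the Henry closure onto a formyl group that is deactivated by three oxygen donors and flanked by a benzyloxy group may be too slow, so that amine-induced oligomerisation of the nitrostyrene consumes 16 before ring C closes. The fallback moves the activation from the phenol to the aldehyde. Setting out from 9 and 16, aldehyde 9 is first condensed with pyrrolidine (1.1 equiv, EtOH, rt) to the zwitterionic 3,5-bis(benzyloxy)-2-methoxy-6-[(pyrrolidin-1-ium-1-ylidene)methyl]phenolate F1, whose iminium carbon is far more electrophilic than the formyl carbon. Addition of 16 in toluene at 80 °C should then give, by oxa-Michael addition and nitro-Mannich closure, racemic 1-{5,7-bis(benzyloxy)-2-[3,5-bis(benzyloxy)-4-methoxyphenyl]-8-methoxy-3-nitrochroman-4-yl}pyrrolidine F2. Warming F2 with benzoic acid in toluene eliminates pyrrolidine (E1cB) and returns the route to 19.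

2. Step 12. Three processes could erode the one-flask cascade: over-oxidation of the electron-rich flavonolate by alkaline peroxide, base-induced retro-oxa-Michael opening of the chromene, and stalling at the ketol stage. The fallback separates the events and removes peroxide from the last oxidation. Setting out from 19, a short epoxidation at 0 °C (H2O2, catalytic NaOH, THF/MeOH) is stopped at the nitro epoxide 20, which is isolated. Compound 20 is opened in wet DMSO with NaHCO3 to the ketol 21 with loss of nitrite. Ketol 21 is then oxidised with Cu(OAc)2 in aqueous acetic acid (divalent copper as a mild α-ketol oxidant) to the 3,4-dione, which tautomerises to 22, where the route is rejoined. This fallback makes no compound outside the list (F0).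

3. Step 6. The very electron-rich phenol may react further with formaldehyde (diarylmethane formation, hydroxymethylation at the para position), or conversion may stall at the hindered site between the hydroxyl and benzyloxy groups. The fallback formylates before the MOM group is removed, by directed ortho-metalation. Setting out from 6, n-BuLi/TMEDA in THF (−78 → −40 °C) should lithiate the position between the MOM ether and the neighbouring benzyloxy group, the MOM ether being the stronger director, and a DMF quench gives 4,6-bis(benzyloxy)-3-methoxy-2-(methoxymethoxy)benzaldehyde F3. Methanolic HCl then removes the MOM group and returns the route to 9.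

Further compounds
F1 | step 11 | 3,5-bis(benzyloxy)-2-methoxy-6-[(pyrrolidin-1-ium-1-ylidene)methyl]phenolate | [O-]c1c(OC)c(OCc2ccccc2)cc(OCc2ccccc2)c1C=[N+]1CCCC1
F2 | step 11 | racemic 1-{5,7-bis(benzyloxy)-2-[3,5-bis(benzyloxy)-4-methoxyphenyl]-8-methoxy-3-nitrochroman-4-yl}pyrrolidine | [O-][N+](=O)C1C(N2CCCC2)c2c(OCc3ccccc3)cc(OCc3ccccc3)c(OC)c2OC1c1cc(OCc2ccccc2)c(OC)c(OCc2ccccc2)c1
F0 | step 12 | none | none
F3 | step 6 | 4,6-bis(benzyloxy)-3-methoxy-2-(methoxymethoxy)benzaldehyde | O=Cc1c(OCOC)c(OC)c(OCc2ccccc2)cc1OCc1ccccc1
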